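All runs are simulated with constants of no real substance.

Starting material outnumbers free catalyst 1000 to one; write a balance on the catalyst too, beside the equilibrium you suspect. You guess that the flask has reached equilibrium and want to pull target out; test that guess first.

| flask | starting material | free catalyst | temperature | remark | time |
|---|---|---|---|---|---|
| Saturday's | 1 M | 1 mM | 35 °C | the very flask that is asked about, followed so far |  |
| Tuesday's | 0.50 M | 1 mM | 30 °C | run made earlier |  |
| flask | 1.0 M | 1.0 mM | 35 °C |  | 8.0 d |

| run | time / d | target / % | starting material / % |
|---|---|---|---|
| Saturday's | 1.25 | 29 | 72 |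
| Saturday's | 2.50 | 33 | 65 |
| Saturday's | 4.00 | 35 | 65 |
| Saturday's | 5.00 | 32 | 69 |
| Saturday's | 6.00 | 33 | 68 |
| Tuesday's | 0.417 | 19 | 83 |
| Tuesday's | 1.04 | 26 | 67 |
| Tuesday's | 2.08 | 31 | 68 |
| Tuesday's | 3.00 | 36 | 63 |
| Tuesday's | 4.00 | 35 | 62 |

(each reading ± 2 percentage points)

- target that was removed still counts
- the numbers in the tables scatter with a standard deviation of 2 percentage points
- what may be going on: starting material + free catalyst <-> free catalyst + target; free catalyst -> spent catalyst
- additions bring no volume worth counting

- noon: at 8.0 d raise the temperature by 20 K, then wait 8.0 d
- spring: at 8.0 d add free catalyst, 50.0 % of the amount charged, then wait 8.0 d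
- summer: change nothing and wait 8.0 d more
- midnight: at 8.0 d take out 90 % of the target then present, then wait 8.0 d

- target, in percent of the starting material first charged, at 8.0 d
- the remedy with the largest gain of target, or "none" below 2 percentage points (noon / spring / summer / midnight / none)
- target present, with what was taken out counted in, in percent of the starting material first charged, after spring
- target present, with what was taken out counted in, in percent of the starting material first charged, after midnight

Saturday's flask levels off at P = 33.2 %, the mean of its target readings from 2.50 d on. Watch how the rise bends. With catalyst of constant strength, a first-order approach to a plateau keeps one rate. Tuesday's run, read against the 35.5 % of its last two readings, gives 1.84 d⁻¹ at 0.417 d but 0.993 d⁻¹ at 2.08 d. That is thin evidence against a scatter of 2 percentage points, yet I commit to it: free catalyst turns into spent catalyst (catalyst deactivation), and the plateau is a stall.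

Read λ = 1.65 d⁻¹ from Saturday's 29 % at 1.25 d, and take it as the decay rate. Then h = ln(2)/λ = 0.421 d, the half-life of free catalyst. Saturday's flask at 8.0 d has passed 19.0 half-lives, so hardly any free catalyst stands in it. My reckoning: now is about P, midnight stays at P, and spring, which brings fresh catalyst, is best, though I cannot size its gain.

The forecast differs on the choice and on midnight: 34 %, midnight, 38 % after spring and 45 % after midnight, called "a hedged choice".

The flask gives 33.7 %, and the best remedy is spring, with 38.7 % against 33.7 % after midnight. Midnight's total equals the target at 8.0 d, where free catalyst stands at 0 %. Use h again, as the estimate it is: it counts the wait of 8.0 d as 19.0 half-lives for the catalyst added in spring, so by this estimate hardly any of that addition is free at the end of the wait.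

    starting material + free catalyst ⇌ free catalyst + target (K = 0.760, k = 34.0 M⁻¹ h⁻¹, Ea = 47.0 kJ mol⁻¹, ΔH = 8.00 kJ mol⁻¹)
    free catalyst → spent catalyst (k = 0.0520 h⁻¹, Ea = 103 kJ mol⁻¹)
    (constants at 35 °C)

In the neighbour flask with 0.0040 M of free catalyst, the estimate h counts 8.0 d as 19.0 half-lives, so hardly any of that charge should be free, and that neighbour flask should have stopped as well. Computed, that neighbour flask holds 0 % free catalyst and 43.1 % target, with 57 % of its starting material left.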